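**Plan**

- The target is all-E (3R,3'R,6'R)-3,19,3'-trihydroxy-7,8-dihydro-β,ε-caroten-8-one (carotenoid numbering, primed = ε-ring half). The first cut is the C14'–C15' σ bond. It joins two unsubstituted sp2 CH carbons between the 13'-methyl alkene and the C15'=C15 alkene, so a stereoretentive Stille coupling of a C19 ε-ring tetraenyl iodide with a C21 keto-tetraenyl stannane can close the chromophore as the last step, with all three hydroxyls and the ketone unprotected.
- Further cuts: C14–C15 (Stille with an (E)-bis-stannyl ethene), C11=C12 and C11'=C12' (two HWE reactions with one C4 iodo-phosphonate), C8–C9 (Nozaki–Hiyama–Kishi), C9'=C10' (HWE on α-ionone), C6–C7 (Stille vinylation of an enol triflate).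
- Forward order: C4 iodo-phosphonate; ε-half from (R)-α-ionone (nitrile, C3' oxidation, reduction, aldehyde, HWE); keto-half from actinol (ring acetaldehyde) and a butynoate-derived C4 vinyl iodide (NHK, unmasking, HWE, oxidation, desilylation, stannylvinylation); final union.
- Stereochemistry: C6' from (R)-α-ionone; C3' by CBS reduction (trans to C6'); C3 from (4R,6R)-actinol. 13E/13'E come from syn-carboalumination, 9E from syn-hydrostannation, 11E/11'E/9'E from HWE, 15E from the (E)-bis-stannane, 7'E from ionone; the Pd couplings retain all of them.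

Key step: step 24

Remark: (R)-α-ionone, (4R,6R)-actinol and (E)-1,2-bis(tributylstannyl)ethene are taken as catalogue chemicals; conjugate bases formed by simple deprotonation (acetylide, enolate, phosphonate carbanions) are treated as forms of the numbered compound and are not numbered separately; TBS = tert-butyldimethylsilyl.

**Route**

Step 1
Reactants: 1 prop-2-yn-1-ol
Product: 3 (E)-3-iodo-2-methylprop-2-en-1-ol, via alkenylalane 2 (not isolated)
Conditions: AlMe3, Cp2ZrCl2 (cat.), CH2Cl2, 0 °C to rt; then I2, THF, −30 to 0 °C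
Reagents that add atoms: trimethylaluminium C[Al](C)C; iodine II
Why: Zirconium-catalysed syn-carboalumination of the terminal alkyne (Negishi carboalumination) puts methyl on the internal and aluminium on the terminal carbon on the same side, and iodinolysis of the C–Al bond with retention fixes the E geometry that later becomes 13E and 13'E.

Step 2
Reactants: 3 (E)-3-iodo-2-methylprop-2-en-1-ol
Product: 4 (E)-3-bromo-1-iodo-2-methylprop-1-ene
Conditions: PBr3, Et2O, 0 °C
Reagents that add atoms: phosphorus tribromide BrP(Br)Br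
Why: SN2 displacement of the activated primary allylic alcohol by bromide (PBr3 bromination) should leave the vinyl iodide and the alkene geometry untouched.

Step 3
Reactants: 4 (E)-3-bromo-1-iodo-2-methylprop-1-ene
Product: 5 diethyl [(E)-3-iodo-2-methylprop-2-en-1-yl]phosphonate
Conditions: P(OEt)3, neat, 90 °C
Reagents that add atoms: triethyl phosphite CCOP(OCC)OCC
Why: Michaelis–Arbuzov reaction of the primary allylic bromide, the vinyl iodide being inert to the phosphite at this temperature.

Step 4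
Reactants: 6 (R)-α-ionone [(E)-4-[(1R)-2,6,6-trimethylcyclohex-2-en-1-yl]but-3-en-2-one]
Product: 7 (2E,4E)-3-methyl-5-[(1R)-2,6,6-trimethylcyclohex-2-en-1-yl]penta-2,4-dienenitrile
Conditions: (EtO)2P(O)CH2CN, NaH (slight deficit), THF, 0 °C to rt; chromatography
Reagents that add atoms: diethyl cyanomethylphosphonate CCOP(=O)(CC#N)OCC
Why: Horner–Wadsworth–Emmons olefination of the methyl ketone by the preformed, weakly basic phosphonate anion (no free base meets the epimerisable C6'–H) should favour the 9'E nitrile, the minor 9'Z isomer being removed by chromatography.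

Step 5
Reactants: 7 (2E,4E)-3-methyl-5-[(1R)-2,6,6-trimethylcyclohex-2-en-1-yl]penta-2,4-dienenitrile
Product: 8 (2E,4E)-3-methyl-5-[(1R)-2,6,6-trimethyl-4-oxocyclohex-2-en-1-yl]penta-2,4-dienenitrile
Conditions: t-BuOOH (aq.), Rh2(cap)4 (cat.), ClCH2CH2Cl, 40 °C, no base
Reagents that add atoms: tert-butyl hydroperoxide CC(C)(C)OO
Why: Metal-catalysed allylic C–H oxidation by tert-butylperoxyl radicals at the only allylic ring methylene (C3', next to C4'=C5') should give the ring enone while the hindered tertiary C6'–H and the electron-poor dienenitrile are left, as in the oxidation of α-ionone derivatives to their 3-oxo compounds.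

Step 6
Reactants: 8 (2E,4E)-3-methyl-5-[(1R)-2,6,6-trimethyl-4-oxocyclohex-2-en-1-yl]penta-2,4-dienenitrile
Product: 9 (2E,4E)-5-[(1R,4R)-4-hydroxy-2,6,6-trimethylcyclohex-2-en-1-yl]-3-methylpenta-2,4-dienenitrile
Conditions: (S)-Me-CBS (20 mol %), catecholborane, toluene, −78 °C
Reagents that add atoms: none
Why: Corey–Bakshi–Shibata reduction in which, with the sp2 C4' flank as the larger carbonyl substituent, the (S)-catalyst should deliver hydride to the ring face syn to the C6' side chain, setting (3'R) with the hydroxyl trans to C6', while nitrile and alkenes are inert to catecholborane at −78 °C.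

Step 7
Reactants: 9 (2E,4E)-5-[(1R,4R)-4-hydroxy-2,6,6-trimethylcyclohex-2-en-1-yl]-3-methylpenta-2,4-dienenitrile
Product: 10 (2E,4E)-5-[(1R,4R)-4-hydroxy-2,6,6-trimethylcyclohex-2-en-1-yl]-3-methylpenta-2,4-dienal
Conditions: DIBAL-H (2.5 equiv), CH2Cl2, −78 °C; aq. Rochelle salt
Reagents that add atoms: water O
Why: DIBAL-H adds once to the conjugated nitrile to give an N-aluminio aldimine that is stable at low temperature and hydrolyses on work-up to the enal (nitrile half-reduction), the hydroxyl only consuming one equivalent of hydride.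

Step 8
Reactants: 10 (2E,4E)-5-[(1R,4R)-4-hydroxy-2,6,6-trimethylcyclohex-2-en-1-yl]-3-methylpenta-2,4-dienal; 5 diethyl [(E)-3-iodo-2-methylprop-2-en-1-yl]phosphonate
Product: 11 (1R,4R)-4-[(1E,3E,5E,7E)-8-iodo-3,7-dimethylocta-1,3,5,7-tetraen-1-yl]-3,5,5-trimethylcyclohex-2-en-1-ol
Conditions: NaHMDS (one extra equiv for the OH), THF, −78 to 0 °C, dark
Reagents that add atoms: none
Why: Horner–Wadsworth–Emmons olefination with the allylic phosphonate anion should form the disubstituted C11'=C12' alkene with high E selectivity and carries the intact E-vinyl iodide into the C19 tetraene.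

Step 9
Reactants: 12 (4R,6R)-4-hydroxy-2,2,6-trimethylcyclohexan-1-one (actinol)
Product: 13 (4R,6R)-4-(tert-butyldimethylsilyloxy)-2,2,6-trimethylcyclohexan-1-one
Conditions: TBSCl, imidazole, DMF, rt
Reagents that add atoms: tert-butyldimethylsilyl chloride CC(C)(C)[Si](C)(C)Cl
Why: Standard silylation of the secondary alcohol so that enolate and organometallic chemistry can follow.

Step 10
Reactants: 13 (4R,6R)-4-(tert-butyldimethylsilyloxy)-2,2,6-trimethylcyclohexan-1-one
Product: 14 (4R)-4-(tert-butyldimethylsilyloxy)-2,6,6-trimethylcyclohex-1-en-1-yl trifluoromethanesulfonate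
Conditions: KHMDS, THF, −78 to 0 °C; PhNTf2, −78 °C to rt
Reagents that add atoms: N-phenylbis(trifluoromethanesulfonimide) O=S(=O)(N(c1ccccc1)S(=O)(=O)C(F)(F)F)C(F)(F)F
Why: The ketone has a single enolisable position (C6–H, C2 being quaternary), so deprotonation gives only the tetrasubstituted enolate, which is O-triflated (enol triflate formation); the C6 centre is erased on purpose and C4 is untouched.

Step 11
Reactants: 14 (4R)-4-(tert-butyldimethylsilyloxy)-2,6,6-trimethylcyclohex-1-en-1-yl trifluoromethanesulfonate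
Product: 15 tert-butyl{[(1R)-4-ethenyl-3,5,5-trimethylcyclohex-3-en-1-yl]oxy}dimethylsilane
Conditions: CH2=CHSnBu3, Pd(PPh3)4 (cat.), LiCl, THF, 70 °C
Reagents that add atoms: tributyl(vinyl)stannane C=C[Sn](CCCC)(CCCC)CCCC
Why: Stille coupling of the enol triflate with vinyltin in the presence of LiCl, a combination established for hindered 2,6,6-trimethylcyclohexenyl triflates, forms the C6–C7 bond.

Step 12
Reactants: 15 tert-butyl{[(1R)-4-ethenyl-3,5,5-trimethylcyclohex-3-en-1-yl]oxy}dimethylsilane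
Product: 17 2-[(4R)-4-(tert-butyldimethylsilyloxy)-2,6,6-trimethylcyclohex-1-en-1-yl]ethan-1-ol, via alkylborane 16 (not isolated)
Conditions: 9-BBN, THF, 0 °C to rt; then NaOH, H2O2, 0 °C
Reagents that add atoms: 9-borabicyclo[3.3.1]nonane B1C2CCCC1CCC2 (boron stays only in 16); hydrogen peroxide OO
Why: Hydroboration–oxidation in which bulky 9-BBN adds only to the monosubstituted vinyl group, boron at the terminal carbon, and leaves the tetrasubstituted ring alkene, so that oxidation gives the primary alcohol at the future C8.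

Step 13
Reactants: 17 2-[(4R)-4-(tert-butyldimethylsilyloxy)-2,6,6-trimethylcyclohex-1-en-1-yl]ethan-1-ol
Product: 18 2-[(4R)-4-(tert-butyldimethylsilyloxy)-2,6,6-trimethylcyclohex-1-en-1-yl]acetaldehyde
Conditions: Dess–Martin periodinane, pyridine, CH2Cl2, 0 °C to rt; used at once
Reagents that add atoms: none
Why: Dess–Martin oxidation under pyridine buffering should give the β,γ-unsaturated aldehyde without acid- or base-induced migration of the ring double bond into conjugation.

Step 14
Reactants: 19 3,3-diethoxyprop-1-yne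
Product: 20 methyl 4,4-diethoxybut-2-ynoate
Conditions: n-BuLi, THF, −78 °C; ClCO2Me, −78 to 0 °C
Reagents that add atoms: methyl chloroformate COC(=O)Cl
Why: Deprotonation of the terminal alkyne and C-acylation of the lithium acetylide with the chloroformate gives the ynoate.

Step 15
Reactants: 20 methyl 4,4-diethoxybut-2-ynoate
Product: 22 methyl (E)-4,4-diethoxy-2-iodobut-2-enoate, via vinylstannane 21 (not isolated)
Conditions: Bu3SnH, Pd(PPh3)4 (cat.), THF, 0 °C to rt; then I2, CH2Cl2, 0 °C
Reagents that add atoms: tributyltin hydride CCCC[SnH](CCCC)CCCC (tin stays only in 21); iodine II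
Why: Palladium-catalysed hydrostannation of the ynoate is a syn addition that places tin α to the ester and hydrogen on the future C10, so the ester carbon (future C19) and the acetal carbon (future C11) end up cis, and iododestannylation with retention gives the vinyl iodide in the same flask.

Step 16
Reactants: 22 methyl (E)-4,4-diethoxy-2-iodobut-2-enoate
Product: 23 (E)-4,4-diethoxy-2-iodobut-2-en-1-ol
Conditions: DIBAL-H (2.2 equiv), CH2Cl2, −78 °C; aq. Rochelle salt
Reagents that add atoms: none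
Why: DIBAL-H reduces the conjugated ester to the allylic alcohol at −78 °C without touching the vinyl iodide or the acetal (ester reduction).

Step 17
Reactants: 23 (E)-4,4-diethoxy-2-iodobut-2-en-1-ol
Product: 24 tert-butyl{[(E)-4,4-diethoxy-2-iodobut-2-en-1-yl]oxy}dimethylsilane
Conditions: TBSCl, imidazole, CH2Cl2, 0 °C to rt
Reagents that add atoms: tert-butyldimethylsilyl chloride CC(C)(C)[Si](C)(C)Cl
Why: Silylation of the primary allylic alcohol keeps the future C19 hydroxyl from lactolising onto C11 once that aldehyde is unmasked.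

Step 18
Reactants: 18 2-[(4R)-4-(tert-butyldimethylsilyloxy)-2,6,6-trimethylcyclohex-1-en-1-yl]acetaldehyde; 24 tert-butyl{[(E)-4,4-diethoxy-2-iodobut-2-en-1-yl]oxy}dimethylsilane
Product: 25 (3E)-3-[(tert-butyldimethylsilyloxy)methyl]-1-[(4R)-4-(tert-butyldimethylsilyloxy)-2,6,6-trimethylcyclohex-1-en-1-yl]-5,5-diethoxypent-3-en-2-ol (both C2 epimers)
Conditions: CrCl2 (4 equiv), NiCl2 (2 mol %), DMSO, rt
Reagents that add atoms: none
Why: Nozaki–Hiyama–Kishi coupling, in which the alkenylchromium(III) species formed from the vinyl iodide with retention adds under non-basic conditions to the enolisable β,γ-unsaturated aldehyde and forms the C8–C9 bond; the new C8 carbinol centre arises as an epimer mixture that step 21 removes.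

Step 19
Reactants: 25 (3E)-3-[(tert-butyldimethylsilyloxy)methyl]-1-[(4R)-4-(tert-butyldimethylsilyloxy)-2,6,6-trimethylcyclohex-1-en-1-yl]-5,5-diethoxypent-3-en-2-ol
Product: 26 (2E)-3-[(tert-butyldimethylsilyloxy)methyl]-5-[(4R)-4-(tert-butyldimethylsilyloxy)-2,6,6-trimethylcyclohex-1-en-1-yl]-4-hydroxypent-2-enal (both C4 epimers)
Conditions: PPTS (cat.), acetone/H2O 10:1, rt
Reagents that add atoms: water O
Why: Mild acid hydrolysis of the allylic diethyl acetal through the conjugated oxocarbenium ion should unmask the C11 aldehyde while both TBS ethers survive, and the C8 hydroxyl, trans to the aldehyde across C9=C10, cannot form a lactol.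

Step 20
Reactants: 26 (2E)-3-[(tert-butyldimethylsilyloxy)methyl]-5-[(4R)-4-(tert-butyldimethylsilyloxy)-2,6,6-trimethylcyclohex-1-en-1-yl]-4-hydroxypent-2-enal; 5 diethyl [(E)-3-iodo-2-methylprop-2-en-1-yl]phosphonate
Product: 27 (3E,5E,7E)-3-[(tert-butyldimethylsilyloxy)methyl]-1-[(4R)-4-(tert-butyldimethylsilyloxy)-2,6,6-trimethylcyclohex-1-en-1-yl]-8-iodo-7-methylocta-3,5,7-trien-2-ol (both C2 epimers)
Conditions: LiHMDS (one extra equiv for the C8–OH), THF, −78 to 0 °C, dark
Reagents that add atoms: none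
Why: Second Horner–Wadsworth–Emmons olefination with phosphonate 5 should form C11=C12 with E selectivity, and it is run at the C8 alcohol oxidation level (lithium alkoxide as spectator) so that neither an acidic C7 methylene nor an enedione Michael acceptor is present.

Step 21
Reactants: 27 (3E,5E,7E)-3-[(tert-butyldimethylsilyloxy)methyl]-1-[(4R)-4-(tert-butyldimethylsilyloxy)-2,6,6-trimethylcyclohex-1-en-1-yl]-8-iodo-7-methylocta-3,5,7-trien-2-ol
Product: 28 (3E,5E,7E)-3-[(tert-butyldimethylsilyloxy)methyl]-1-[(4R)-4-(tert-butyldimethylsilyloxy)-2,6,6-trimethylcyclohex-1-en-1-yl]-8-iodo-7-methylocta-3,5,7-trien-2-one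
Conditions: Dess–Martin periodinane, pyridine, CH2Cl2, 0 °C
Reagents that add atoms: none
Why: Dess–Martin oxidation converts both epimers of the secondary allylic alcohol into the C8 ketone under buffered, non-basic conditions that should leave the C7 methylene, the vinyl iodide and the silyl ethers alone.

Step 22
Reactants: 28 (3E,5E,7E)-3-[(tert-butyldimethylsilyloxy)methyl]-1-[(4R)-4-(tert-butyldimethylsilyloxy)-2,6,6-trimethylcyclohex-1-en-1-yl]-8-iodo-7-methylocta-3,5,7-trien-2-one
Product: 29 (3E,5E,7E)-3-(hydroxymethyl)-1-[(4R)-4-hydroxy-2,6,6-trimethylcyclohex-1-en-1-yl]-8-iodo-7-methylocta-3,5,7-trien-2-one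
Conditions: HF·pyridine, pyridine, THF, 0 °C to rt
Reagents that add atoms: none
Why: Buffered HF·pyridine should cleave both silyl ethers (fluoride-mediated desilylation) without base, so the β,γ-unsaturated ketone is not drawn into conjugation and the vinyl iodide is unaffected; deprotecting here leaves nothing to do after the final coupling.

Step 23
Reactants: 29 (3E,5E,7E)-3-(hydroxymethyl)-1-[(4R)-4-hydroxy-2,6,6-trimethylcyclohex-1-en-1-yl]-8-iodo-7-methylocta-3,5,7-trien-2-one; 30 (E)-1,2-bis(tributylstannyl)ethene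
Product: 31 (3E,5E,7E,9E)-3-(hydroxymethyl)-1-[(4R)-4-hydroxy-2,6,6-trimethylcyclohex-1-en-1-yl]-7-methyl-10-(tributylstannyl)deca-3,5,7,9-tetraen-2-one
Conditions: 30 (4 equiv), Pd2(dba)3 (cat.), AsPh3, NMP, rt, dark; Et3N-deactivated silica
Reagents that add atoms: none
Why: Stille coupling of the alkenyl iodide with an excess of the symmetrical (E)-bis-stannane should stop at mono-coupling and transfer the C15=C15' unit with retention, and the polar diol product separates easily from the non-polar excess reagent.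

Step 24
Reactants: 11 (1R,4R)-4-[(1E,3E,5E,7E)-8-iodo-3,7-dimethylocta-1,3,5,7-tetraen-1-yl]-3,5,5-trimethylcyclohex-2-en-1-ol; 31 (3E,5E,7E,9E)-3-(hydroxymethyl)-1-[(4R)-4-hydroxy-2,6,6-trimethylcyclohex-1-en-1-yl]-7-methyl-10-(tributylstannyl)deca-3,5,7,9-tetraen-2-one
Product: 32 all-E (3R,3'R,6'R)-3,19,3'-trihydroxy-7,8-dihydro-β,ε-caroten-8-one (target)
Conditions: Pd2(dba)3·CHCl3 (5 mol %), AsPh3 (40 mol %), degassed NMP, rt to 40 °C, argon, dark
Reagents that add atoms: none
Why: Stille cross-coupling in which Pd(0) inserts into the C14'–I bond of 11 with retention, the C15' stannyl terminus of 31 transmetalates (AsPh3 speeds this rate-limiting step) and reductive elimination forms the C14'–C15' σ bond between two unhindered sp2 CH carbons, completing the all-E octaene–enone chromophore. The closest known reaction type is the Pd2(dba)3/AsPh3-mediated union of polyenyl iodides with polyenyl stannanes used for retinoids and carotenoids. No ring is closed and no stereocentre is created; the step only has to transfer the preset 13'E and 15'E geometries, which oxidative addition and transmetalation both do with retention. The selectivity needed is reaction at C–I and C–Sn only, in the presence of three free hydroxyls, the C8 ketone with its enolisable C7 methylene and the acid-labile ε-ring allylic alcohol; the neutral, base- and fluoride-free conditions near room temperature should secure it. E/Z scrambling and homocoupling should be held back by exclusion of light and oxygen and by the absence of substituents on both coupling carbons, so that coupling outruns isomerisation.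

**Compound list**

1 | prop-2-yn-1-ol | C#CCO | starting material
2 | dimethylaluminium (E)-3-(dimethylalumanyl)-2-methylprop-2-en-1-olate (alkenylalane) | C[Al](C)/C=C(\C)CO[Al](C)C | intermediate
3 | (E)-3-iodo-2-methylprop-2-en-1-ol | OC/C(C)=C/I | intermediate
4 | (E)-3-bromo-1-iodo-2-methylprop-1-ene | BrC/C(C)=C/I | intermediate
5 | diethyl [(E)-3-iodo-2-methylprop-2-en-1-yl]phosphonate | CCOP(=O)(OCC)C/C(C)=C/I | intermediate
6 | (R)-α-ionone, (E)-4-[(1R)-2,6,6-trimethylcyclohex-2-en-1-yl]but-3-en-2-one | CC1=CCCC(C)(C)[C@H]1/C=C/C(C)=O | starting material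
7 | (2E,4E)-3-methyl-5-[(1R)-2,6,6-trimethylcyclohex-2-en-1-yl]penta-2,4-dienenitrile | CC1=CCCC(C)(C)[C@H]1/C=C/C(C)=C/C#N | intermediate
8 | (2E,4E)-3-methyl-5-[(1R)-2,6,6-trimethyl-4-oxocyclohex-2-en-1-yl]penta-2,4-dienenitrile | CC1=CC(=O)CC(C)(C)[C@H]1/C=C/C(C)=C/C#N | intermediate
9 | (2E,4E)-5-[(1R,4R)-4-hydroxy-2,6,6-trimethylcyclohex-2-en-1-yl]-3-methylpenta-2,4-dienenitrile | CC1=C[C@H](O)CC(C)(C)[C@H]1/C=C/C(C)=C/C#N | intermediate
10 | (2E,4E)-5-[(1R,4R)-4-hydroxy-2,6,6-trimethylcyclohex-2-en-1-yl]-3-methylpenta-2,4-dienal | CC1=C[C@H](O)CC(C)(C)[C@H]1/C=C/C(C)=C/C=O | intermediate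
11 | (1R,4R)-4-[(1E,3E,5E,7E)-8-iodo-3,7-dimethylocta-1,3,5,7-tetraen-1-yl]-3,5,5-trimethylcyclohex-2-en-1-ol | CC1=C[C@H](O)CC(C)(C)[C@H]1/C=C/C(C)=C/C=C/C(C)=C/I | intermediate
12 | (4R,6R)-4-hydroxy-2,2,6-trimethylcyclohexan-1-one (actinol) | O=C1[C@H](C)C[C@@H](O)CC1(C)C | starting material
13 | (4R,6R)-4-(tert-butyldimethylsilyloxy)-2,2,6-trimethylcyclohexan-1-one | O=C1[C@H](C)C[C@@H](O[Si](C)(C)C(C)(C)C)CC1(C)C | intermediate
14 | (4R)-4-(tert-butyldimethylsilyloxy)-2,6,6-trimethylcyclohex-1-en-1-yl trifluoromethanesulfonate | FC(F)(F)S(=O)(=O)OC1=C(C)C[C@@H](O[Si](C)(C)C(C)(C)C)CC1(C)C | intermediate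
15 | tert-butyl{[(1R)-4-ethenyl-3,5,5-trimethylcyclohex-3-en-1-yl]oxy}dimethylsilane | C=CC1=C(C)C[C@@H](O[Si](C)(C)C(C)(C)C)CC1(C)C | intermediate
16 | 9-{2-[(4R)-4-(tert-butyldimethylsilyloxy)-2,6,6-trimethylcyclohex-1-en-1-yl]ethyl}-9-borabicyclo[3.3.1]nonane (alkylborane) | B1(CCC2=C(C)C[C@@H](O[Si](C)(C)C(C)(C)C)CC2(C)C)C3CCCC1CCC3 | intermediate
17 | 2-[(4R)-4-(tert-butyldimethylsilyloxy)-2,6,6-trimethylcyclohex-1-en-1-yl]ethan-1-ol | OCCC1=C(C)C[C@@H](O[Si](C)(C)C(C)(C)C)CC1(C)C | intermediate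
18 | 2-[(4R)-4-(tert-butyldimethylsilyloxy)-2,6,6-trimethylcyclohex-1-en-1-yl]acetaldehyde | O=CCC1=C(C)C[C@@H](O[Si](C)(C)C(C)(C)C)CC1(C)C | intermediate
19 | 3,3-diethoxyprop-1-yne | C#CC(OCC)OCC | starting material
20 | methyl 4,4-diethoxybut-2-ynoate | COC(=O)C#CC(OCC)OCC | intermediate
21 | methyl (E)-4,4-diethoxy-2-(tributylstannyl)but-2-enoate (vinylstannane) | COC(=O)/C(=C\C(OCC)OCC)[Sn](CCCC)(CCCC)CCCC | intermediate
22 | methyl (E)-4,4-diethoxy-2-iodobut-2-enoate | COC(=O)/C(I)=C\C(OCC)OCC | intermediate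
23 | (E)-4,4-diethoxy-2-iodobut-2-en-1-ol | OC/C(I)=C\C(OCC)OCC | intermediate
24 | tert-butyl{[(E)-4,4-diethoxy-2-iodobut-2-en-1-yl]oxy}dimethylsilane | CC(C)(C)[Si](C)(C)OC/C(I)=C\C(OCC)OCC | intermediate
25 | (3E)-3-[(tert-butyldimethylsilyloxy)methyl]-1-[(4R)-4-(tert-butyldimethylsilyloxy)-2,6,6-trimethylcyclohex-1-en-1-yl]-5,5-diethoxypent-3-en-2-ol, both C2 epimers | CCOC(OCC)/C=C(\CO[Si](C)(C)C(C)(C)C)C(O)CC1=C(C)C[C@@H](O[Si](C)(C)C(C)(C)C)CC1(C)C | intermediate
26 | (2E)-3-[(tert-butyldimethylsilyloxy)methyl]-5-[(4R)-4-(tert-butyldimethylsilyloxy)-2,6,6-trimethylcyclohex-1-en-1-yl]-4-hydroxypent-2-enal, both C4 epimers | O=C/C=C(\CO[Si](C)(C)C(C)(C)C)C(O)CC1=C(C)C[C@@H](O[Si](C)(C)C(C)(C)C)CC1(C)C | intermediate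
27 | (3E,5E,7E)-3-[(tert-butyldimethylsilyloxy)methyl]-1-[(4R)-4-(tert-butyldimethylsilyloxy)-2,6,6-trimethylcyclohex-1-en-1-yl]-8-iodo-7-methylocta-3,5,7-trien-2-ol, both C2 epimers | I/C=C(C)/C=C/C=C(\CO[Si](C)(C)C(C)(C)C)C(O)CC1=C(C)C[C@@H](O[Si](C)(C)C(C)(C)C)CC1(C)C | intermediate
28 | (3E,5E,7E)-3-[(tert-butyldimethylsilyloxy)methyl]-1-[(4R)-4-(tert-butyldimethylsilyloxy)-2,6,6-trimethylcyclohex-1-en-1-yl]-8-iodo-7-methylocta-3,5,7-trien-2-one | I/C=C(C)/C=C/C=C(\CO[Si](C)(C)C(C)(C)C)C(=O)CC1=C(C)C[C@@H](O[Si](C)(C)C(C)(C)C)CC1(C)C | intermediate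
29 | (3E,5E,7E)-3-(hydroxymethyl)-1-[(4R)-4-hydroxy-2,6,6-trimethylcyclohex-1-en-1-yl]-8-iodo-7-methylocta-3,5,7-trien-2-one | I/C=C(C)/C=C/C=C(\CO)C(=O)CC1=C(C)C[C@@H](O)CC1(C)C | intermediate
30 | (E)-1,2-bis(tributylstannyl)ethene | CCCC[Sn](CCCC)(CCCC)/C=C/[Sn](CCCC)(CCCC)CCCC | starting material
31 | (3E,5E,7E,9E)-3-(hydroxymethyl)-1-[(4R)-4-hydroxy-2,6,6-trimethylcyclohex-1-en-1-yl]-7-methyl-10-(tributylstannyl)deca-3,5,7,9-tetraen-2-one | CCCC[Sn](CCCC)(CCCC)/C=C/C=C(C)/C=C/C=C(\CO)C(=O)CC1=C(C)C[C@@H](O)CC1(C)C | intermediate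
32 | all-E (3R,3'R,6'R)-3,19,3'-trihydroxy-7,8-dihydro-β,ε-caroten-8-one | CC1=C[C@H](O)CC(C)(C)[C@H]1/C=C/C(C)=C/C=C/C(C)=C/C=C/C=C(C)/C=C/C=C(\CO)C(=O)CC1=C(C)C[C@@H](O)CC1(C)C | target

**Count and risks**

Total step count: 24. Longest linear sequence: 12 steps (12 to 32 through steps 9–13 and 18–24).

Three steps most likely to fail:

Step 24. Transmetalation of the electron-poor tetraenyl stannane may be slow enough for palladium-mediated E/Z isomerisation of the long polyene, protodestannylation and homocoupling to compete. The fallback replaces tin by boron and sets out from 29. Suzuki–Miyaura mono-coupling of 29 with an excess of commercial (E)-1,2-bis(pinacolboryl)ethene (Pd(PPh3)4, aq. K3PO4, THF, rt) should give (3E,5E,7E,9E)-3-(hydroxymethyl)-1-[(4R)-4-hydroxy-2,6,6-trimethylcyclohex-1-en-1-yl]-7-methyl-10-(4,4,5,5-tetramethyl-1,3,2-dioxaborolan-2-yl)deca-3,5,7,9-tetraen-2-one F1. A thallium(I) ethoxide-accelerated Suzuki–Miyaura coupling of this boronate with 11 (Pd(PPh3)4, TlOEt, THF/H2O, rt, dark) comes back to the route at 32.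

Step 6. Facial selectivity may be poor if the neopentyl C2' flank or the ring conformation opposes catalyst control, so that the cis (3'S) epimer forms. The fallback sets out from 8 and uses substrate-independent inversion. Luche reduction (NaBH4, CeCl3·7H2O, MeOH, −40 °C) should give both C3' epimers; the trans epimer is 9 itself. The cis epimer (2E,4E)-5-[(1R,4S)-4-hydroxy-2,6,6-trimethylcyclohex-2-en-1-yl]-3-methylpenta-2,4-dienenitrile F2 is separated and inverted by a Mitsunobu reaction (4-nitrobenzoic acid, PPh3, DIAD, THF, 0 °C) to (1R,4R)-4-[(1E,3E)-4-cyano-3-methylbuta-1,3-dien-1-yl]-3,5,5-trimethylcyclohex-2-en-1-yl 4-nitrobenzoate F3. Methanolysis (K2CO3, MeOH, 0 °C) returns to the route at 9.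

Step 20. The C8 alkoxide formed under the basic conditions may trigger 1,3 O-to-O silyl migration from the C19 oxygen, which would misdirect the later oxidation, and may lower the E selectivity. The fallback sets out from 26 and avoids the alkoxide. Silylation (TESCl, imidazole, CH2Cl2, 0 °C) gives (2E)-3-[(tert-butyldimethylsilyloxy)methyl]-5-[(4R)-4-(tert-butyldimethylsilyloxy)-2,6,6-trimethylcyclohex-1-en-1-yl]-4-(triethylsilyloxy)pent-2-enal F4. Horner–Wadsworth–Emmons olefination with 5 (LiHMDS, THF, −78 to 0 °C) gives triethyl{[(3E,5E,7E)-3-[(tert-butyldimethylsilyloxy)methyl]-1-[(4R)-4-(tert-butyldimethylsilyloxy)-2,6,6-trimethylcyclohex-1-en-1-yl]-8-iodo-7-methylocta-3,5,7-trien-2-yl]oxy}silane F5. Selective cleavage of the secondary triethylsilyl ether (PPTS, MeOH/CH2Cl2, 0 °C) comes back to the route at 27.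

**Further compounds**

F1 | step 24 | (3E,5E,7E,9E)-3-(hydroxymethyl)-1-[(4R)-4-hydroxy-2,6,6-trimethylcyclohex-1-en-1-yl]-7-methyl-10-(4,4,5,5-tetramethyl-1,3,2-dioxaborolan-2-yl)deca-3,5,7,9-tetraen-2-one | CC1(C)OB(/C=C/C=C(C)/C=C/C=C(\CO)C(=O)CC2=C(C)C[C@@H](O)CC2(C)C)OC1(C)C
F2 | step 6 | (2E,4E)-5-[(1R,4S)-4-hydroxy-2,6,6-trimethylcyclohex-2-en-1-yl]-3-methylpenta-2,4-dienenitrile | CC1=C[C@@H](O)CC(C)(C)[C@H]1/C=C/C(C)=C/C#N
F3 | step 6 | (1R,4R)-4-[(1E,3E)-4-cyano-3-methylbuta-1,3-dien-1-yl]-3,5,5-trimethylcyclohex-2-en-1-yl 4-nitrobenzoate | CC1=C[C@H](OC(=O)c2ccc(cc2)[N+](=O)[O-])CC(C)(C)[C@H]1/C=C/C(C)=C/C#N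
F4 | step 20 | (2E)-3-[(tert-butyldimethylsilyloxy)methyl]-5-[(4R)-4-(tert-butyldimethylsilyloxy)-2,6,6-trimethylcyclohex-1-en-1-yl]-4-(triethylsilyloxy)pent-2-enal | O=C/C=C(\CO[Si](C)(C)C(C)(C)C)C(O[Si](CC)(CC)CC)CC1=C(C)C[C@@H](O[Si](C)(C)C(C)(C)C)CC1(C)C
F5 | step 20 | triethyl{[(3E,5E,7E)-3-[(tert-butyldimethylsilyloxy)methyl]-1-[(4R)-4-(tert-butyldimethylsilyloxy)-2,6,6-trimethylcyclohex-1-en-1-yl]-8-iodo-7-methylocta-3,5,7-trien-2-yl]oxy}silane | I/C=C(C)/C=C/C=C(\CO[Si](C)(C)C(C)(C)C)C(O[Si](CC)(CC)CC)CC1=C(C)C[C@@H](O[Si](C)(C)C(C)(C)C)CC1(C)C
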